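The runs are calculated from invented constants, noise included.

Early times give me the clock of this reaction, so I start at the first row of the dusk run.

| flask | starting complex | incoming ligand | leaving ligand | scavenger | remark | time |
|---|---|---|---|---|---|---|
| dusk | 0.015 M (fed, over 15 min) | 0.116 M | 0.145 M | 0.0435 M | run made earlier |  |
| autumn | 0.058 M (fed, over 15 min) | 0.116 M | 0.145 M | 0.0435 M | run made earlier |  |
| spring | 0.029 M (fed, over 15 min) | 0.116 M | 0.145 M | 0.022 M | run made earlier |  |
| flask | 0.029 M (fed, over 15 min) | 0.116 M | 0.145 M | 0.0435 M |  | 50 min |

| run | time / min | starting complex / % | complex with two exchanged / % |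
|---|---|---|---|
| dusk | 3.00 | 14.3 | 0 |
| dusk | 6.00 | 21.5 | 0.8 |
| dusk | 12.0 | 28.1 | 5.6 |
| dusk | 20.0 | 11.2 | 8.2 |
| dusk | 40.0 | 0.4 | 3.6 |
| autumn | 8.00 | 25.8 | 3.0 |
| autumn | 15.0 | 38.3 | 6.1 |
| autumn | 25.0 | 16.6 | 8.0 |
| autumn | 30.0 | 12.4 | 8.8 |
| autumn | 40.0 | 8.5 | 8.3 |
| spring | 8.00 | 25.0 | 3.2 |
| spring | 15.0 | 32.2 | 6.5 |
| spring | 25.0 | 7.9 | 8.3 |
| spring | 30.0 | 4.4 | 6.6 |
| spring | 40.0 | 1.7 | 5.4 |

(scatter of a reading: 0.3 percentage points)

- for leaving ligand the idle adduct is counted in
- the numbers in the tables scatter with a standard deviation of 0.3 percentage points
- on the list of suspects stand: scavenger + leaving ligand -> scavenged by-product; complex with two exchanged + incoming ligand -> leaving ligand + complex with three exchanged; starting complex + incoming ligand -> leaving ligand + complex with one exchanged; complex with one exchanged + incoming ligand -> leaving ligand + complex with two exchanged; leaving ligand + incoming ligand <-> idle adduct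
- percentages count the whole charge, also what has not yet gone in
- the earlier runs do not show how much of incoming ligand is bound; that part of a forecast is a guess

* part of the starting complex that has reacted at 50 min
* share of the unused incoming ligand that is free and not bound as idle adduct, at 50 min

By 3.00 min the dusk feed has delivered 20.0 % of the charge, yet 14.3 % stands as starting complex. Dividing that loss by the area under a roughly straight rise from zero gives a decay rate of 0.266 min⁻¹, a time constant of 3.76 min. I take the decay of starting complex as pseudo-first-order, with a rate proportional to free [incoming ligand]. Treating the charge as free, I divide by it and get my ligand constant, the decay rate of starting complex per unit of free [incoming ligand]: 2.29 L mol⁻¹ min⁻¹.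

Now I read the last rows against each other. From 30.0 min to 40.0 min the spring run reads a decay of 0.0951 min⁻¹ and the autumn run 0.0378 min⁻¹, so autumn, which has more starting complex and also more scavenger, has the slower tail. Through my constant, these rates read as free [incoming ligand] of 0.0415 M in spring and 0.0165 M in autumn.

Spring has the flask's charges of starting complex, incoming ligand and leaving ligand, with less scavenger. I therefore take its 7.9 % at 25.0 min and run its tail rate on to 50 min, which gives me 99.3 % of the starting complex reacted. The runs give me no figure for the free share of the unused incoming ligand.

The forecast says 99.5 % reacted (98.7 % to 99.9 %) and a free share of 45 % (27 % to 62 %), the share being “largely a guess”.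

The flask gives 99.4 % reacted and a free share of 89.8 %, the share lying above the forecast's range. The equilibrium constant of the idle adduct times [leaving ligand] at the start is 0.097, well below one. At 50.0 min free incoming ligand in the flask stands at 32.5 % of its charge, so my constant gives starting complex a time constant at that moment of 11.6 min, which is shorter than the 50 min of the run.

    scavenger + leaving ligand → scavenged by-product (k = 1.28 L mol⁻¹ min⁻¹)
    complex with two exchanged + incoming ligand → leaving ligand + complex with three exchanged (k = 4.72 L mol⁻¹ min⁻¹)
    starting complex + incoming ligand → leaving ligand + complex with one exchanged (k = 2.21 L mol⁻¹ min⁻¹)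
    complex with one exchanged + incoming ligand → leaving ligand + complex with two exchanged (k = 0.875 L mol⁻¹ min⁻¹)
    leaving ligand + incoming ligand ⇌ idle adduct, settled at all times (K = 0.667 L mol⁻¹)

The neighbour flask with 0.073 M of starting complex ends with free incoming ligand at 2.37 % of its charge, so my constant gives starting complex a time constant at that moment of 159 min, longer than the run. Computed, that neighbour has 86.4 % reacted at 50 min.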